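**Strategy.** The six-membered ring is never built as such. Its stereocentre C5 (ring numbered as cyclohex-2-en-1-ol: C1 carbinol, C2 bearing CH2O, C5 bearing the side chain) lies between two methylene groups, C4 and C6, so C1–C6–C5–C4 is read as a prochiral 3-alkynylcyclobutanone and C2=C3 plus the CH2O carbon as a silylated propargyl ether. A nickel-catalysed, ligand-controlled insertion of this alkyne into one of the two enantiotopic acyl–CH2 bonds expands the four-membered ring by two atoms, forms C1–C2 and C3–C4 and sets C5 in one operation. The side chain follows by ruthenium-catalysed alkene–alkyne coupling; acylation and cis-selective Luche reduction complete the route.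

Key step: step 3

Assumption: compounds 1, 3 and 8 and the reagents TIPS-EBX, benzylchlorodimethylsilane, vinylmagnesium bromide and isobutyryl chloride are taken as purchasable, and the phosphoramidite antipode that leads to (5R)-6 has to be found by experiment (both antipodes are available).

**Step 1**
Reactants: 1 3-oxocyclobutane-1-carboxylic acid
Product: 2 3-[(triisopropylsilyl)ethynyl]cyclobutan-1-one
Conditions: TIPS-EBX (1.5 equiv), Ir[dF(CF3)ppy]2(dtbbpy)PF6 (1 mol%), Cs2CO3, CH2Cl2, blue LEDs, rt
Reagents that add atoms: TIPS-EBX, 1-[(triisopropylsilyl)ethynyl]-1,2-benziodoxol-3(1H)-one, CC(C)[Si](C(C)C)(C(C)C)C#CI1OC(=O)c2ccccc12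
Why: Photoredox decarboxylative alkynylation, in which the excited iridium photocatalyst oxidises the caesium carboxylate of 1, the 3-oxocyclobutyl radical left after loss of CO2 adds to the iodine-bound alkyne carbon of the hypervalent iodine reagent and β-fragmentation releases the silyl alkyne; no stereocentre arises because 2 is achiral.

**Step 2**
Reactants: 3 tert-butyldimethyl(prop-2-yn-1-yloxy)silane
Product: 5 benzyl(3-{[tert-butyl(dimethyl)silyl]oxy}prop-1-yn-1-yl)dimethylsilane, via lithium acetylide 4 (not isolated)
Conditions: n-BuLi, THF, −78 °C; then BnMe2SiCl, −78 °C → rt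
Reagents that add atoms: benzylchlorodimethylsilane, C[Si](C)(Cl)Cc1ccccc1
Why: Deprotonation of the terminal alkyne and C-silylation of the lithium acetylide is a standard alkynylsilane synthesis, and the benzyldimethylsilyl group is chosen because it should direct the regiochemistry at nickel and is later cleaved from a vinylic carbon by fluoride.

**Step 3**
Reactants: 2 3-[(triisopropylsilyl)ethynyl]cyclobutan-1-one; 5 benzyl(3-{[tert-butyl(dimethyl)silyl]oxy}prop-1-yn-1-yl)dimethylsilane
Product: 6 (5R)-3-[benzyl(dimethyl)silyl]-2-({[tert-butyl(dimethyl)silyl]oxy}methyl)-5-[(triisopropylsilyl)ethynyl]cyclohex-2-en-1-one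
Conditions: Ni(cod)2 (10 mol%), binaphthol-derived N,N-bis(1-phenylethyl)phosphoramidite (20 mol%; diastereomer with the axis opposite in descriptor to both benzylic centres, antipode chosen for the C5 configuration of 6), 5 (1.5 equiv), toluene, 80 °C
Reagents that add atoms: none
Why: Proposed new method: zerovalent nickel couples the carbonyl group of 2 and the alkyne of 5 oxidatively to a spiro oxanickelacyclopentene (silicon on the nickel-bound carbon, the CH2OTBS-bearing carbon bonded to the former carbonyl carbon), strain-driven β-carbon elimination then cleaves one of the two enantiotopic C(=O)–CH2 bonds of the four-membered ring, and C(sp3)–C(sp2) reductive elimination from the resulting seven-membered nickelacycle closes the six-membered ring, a formal [4+2] annulation that enlarges the ring by the two alkyne carbons. The closest known reaction type is the racemic nickel/trialkylphosphine-catalysed intermolecular insertion of internal alkynes into 3-substituted cyclobutanones, together with the enantioselective intramolecular alkene insertion into cyclobutanones under nickel/phosphoramidite catalysis; new here is the ligand-controlled intermolecular desymmetrisation with a silyl alkyne. The only new stereocentre, C5, is fixed by the chiral phosphoramidite on nickel, which decides which enantiotopic ring bond migrates to the metal. Regioselectivity (silicon at C3, CH2O carbon at C2) rests on the known preference of silyl alkynes to place silicon next to nickel in carbonyl–alkyne oxidative cyclisation. Chemoselectivity for 5 over the alkyne of 2 rests on the bulk of the TIPS group and the excess of 5, and reductive elimination is expected to outrun β-hydride elimination because the nickelacycle holds the C5–H bond away from the metal.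

**Step 4**
Reactants: 6 (5R)-3-[benzyl(dimethyl)silyl]-2-({[tert-butyl(dimethyl)silyl]oxy}methyl)-5-[(triisopropylsilyl)ethynyl]cyclohex-2-en-1-one
Product: 7 (5S)-5-ethynyl-2-(hydroxymethyl)cyclohex-2-en-1-one
Conditions: TBAF (5 equiv), wet THF, 0 °C → rt
Reagents that add atoms: none
Why: Fluoride-mediated global desilylation, in which TBAF cleaves the TBS ether and the alkynyl–TIPS bond and debenzylates the benzyldimethylsilyl group to a fluorosilane whose silicate is protodesilylated at the vinylic carbon (helped by the cis CH2O− group in the sense of a Brook-type C-to-O silyl shift); C5 is untouched and its descriptor changes from R to S only because silicon no longer raises the CIP rank of the C4 branch.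

**Step 5**
Reactants: 8 (S)-2-methylglycidol, [(2S)-2-methyloxiran-2-yl]methanol
Product: 9 (2R)-2-methylpent-4-ene-1,2-diol
Conditions: CH2=CHMgBr (3 equiv), CuI (10 mol%), THF, −30 → 0 °C; aq. NH4Cl
Reagents that add atoms: vinylmagnesium bromide, C=C[Mg]Br
Why: Copper-catalysed Grignard opening of the 2,2-disubstituted epoxide at its unsubstituted CH2 terminus (SN2) after deprotonation of the hydroxyl by the first equivalent of reagent; the quaternary stereocentre is not touched and its descriptor changes from S to R only by CIP ranking.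

**Step 6**
Reactants: 7 (5S)-5-ethynyl-2-(hydroxymethyl)cyclohex-2-en-1-one; 9 (2R)-2-methylpent-4-ene-1,2-diol
Product: 10 (5S)-5-[(4E,6R)-6,7-dihydroxy-6-methylhepta-1,4-dien-2-yl]-2-(hydroxymethyl)cyclohex-2-en-1-one
Conditions: [CpRu(MeCN)3]PF6 (10 mol%), 9 (1.5 equiv), acetone, rt
Reagents that add atoms: none
Why: Ruthenium-catalysed alkene–alkyne coupling (formal intermolecular Alder-ene reaction), in which oxidative cyclisation at cationic CpRu forms the new C–C bond at the internal alkyne carbon (branched mode, favoured by the α-branched propargylic position) and β-hydride elimination from the allylic CH2 followed by reductive elimination gives the 1,4-diene with an E-configured disubstituted alkene; no stereocentre is formed or touched.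

**Step 7**
Reactants: 10 (5S)-5-[(4E,6R)-6,7-dihydroxy-6-methylhepta-1,4-dien-2-yl]-2-(hydroxymethyl)cyclohex-2-en-1-one
Product: 11 [(4S)-4-{(4E,6R)-6-hydroxy-6-methyl-7-[(2-methylpropanoyl)oxy]hepta-1,4-dien-2-yl}-6-oxocyclohex-1-en-1-yl]methyl 2-methylpropanoate
Conditions: i-PrCOCl (2.4 equiv), 2,4,6-collidine, CH2Cl2, −20 → 0 °C
Reagents that add atoms: isobutyryl chloride, CC(C)C(=O)Cl
Why: Esterification of the two primary hydroxyl groups with an acid chloride and a non-nucleophilic pyridine base, the tertiary alcohol being too hindered to react and the collidine avoiding SN2' attack on the 2-(acyloxymethyl)enone.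

**Step 8**
Reactants: 11 [(4S)-4-{(4E,6R)-6-hydroxy-6-methyl-7-[(2-methylpropanoyl)oxy]hepta-1,4-dien-2-yl}-6-oxocyclohex-1-en-1-yl]methyl 2-methylpropanoate
Product: 12 [(4S,6S)-6-hydroxy-4-{(4E,6R)-6-hydroxy-6-methyl-7-[(2-methylpropanoyl)oxy]hepta-1,4-dien-2-yl}cyclohex-1-en-1-yl]methyl 2-methylpropanoate
Conditions: NaBH4, CeCl3·7H2O, MeOH, −78 °C; aq. NH4Cl
Reagents that add atoms: none
Why: Luche reduction, in which the cerium-activated borohydride reduces the enone carbonyl in 1,2-fashion without touching the esters and axial hydride delivery to the half-chair with the alkenyl substituent pseudo-equatorial should give the pseudo-equatorial alcohol cis to the side chain (new centre S), as in the reduction of carvone to cis-carveol.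

**Compound list**
1 | 3-oxocyclobutane-1-carboxylic acid | O=C1CC(C(=O)O)C1 | starting material
2 | 3-[(triisopropylsilyl)ethynyl]cyclobutan-1-one | CC(C)[Si](C(C)C)(C(C)C)C#CC1CC(=O)C1 | intermediate
3 | tert-butyldimethyl(prop-2-yn-1-yloxy)silane | C#CCO[Si](C)(C)C(C)(C)C | starting material
4 | lithium acetylide of 3, [3-{[tert-butyl(dimethyl)silyl]oxy}prop-1-yn-1-yl]lithium | [Li]C#CCO[Si](C)(C)C(C)(C)C | intermediate (not isolated)
5 | benzyl(3-{[tert-butyl(dimethyl)silyl]oxy}prop-1-yn-1-yl)dimethylsilane | CC(C)(C)[Si](C)(C)OCC#C[Si](C)(C)Cc1ccccc1 | intermediate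
6 | (5R)-3-[benzyl(dimethyl)silyl]-2-({[tert-butyl(dimethyl)silyl]oxy}methyl)-5-[(triisopropylsilyl)ethynyl]cyclohex-2-en-1-one | CC(C)[Si](C(C)C)(C(C)C)C#C[C@H]1CC([Si](C)(C)Cc2ccccc2)=C(CO[Si](C)(C)C(C)(C)C)C(=O)C1 | intermediate
7 | (5S)-5-ethynyl-2-(hydroxymethyl)cyclohex-2-en-1-one | C#C[C@H]1CC=C(CO)C(=O)C1 | intermediate
8 | (S)-2-methylglycidol, [(2S)-2-methyloxiran-2-yl]methanol | C1[C@@](C)(O1)CO | starting material
9 | (2R)-2-methylpent-4-ene-1,2-diol | C=CC[C@@](C)(O)CO | intermediate
10 | (5S)-5-[(4E,6R)-6,7-dihydroxy-6-methylhepta-1,4-dien-2-yl]-2-(hydroxymethyl)cyclohex-2-en-1-one | C=C(C/C=C/[C@@](C)(O)CO)[C@H]1CC=C(CO)C(=O)C1 | intermediate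
11 | [(4S)-4-{(4E,6R)-6-hydroxy-6-methyl-7-[(2-methylpropanoyl)oxy]hepta-1,4-dien-2-yl}-6-oxocyclohex-1-en-1-yl]methyl 2-methylpropanoate | C=C(C/C=C/[C@@](C)(O)COC(=O)C(C)C)[C@H]1CC=C(COC(=O)C(C)C)C(=O)C1 | intermediate
12 | [(4S,6S)-6-hydroxy-4-{(4E,6R)-6-hydroxy-6-methyl-7-[(2-methylpropanoyl)oxy]hepta-1,4-dien-2-yl}cyclohex-1-en-1-yl]methyl 2-methylpropanoate | C=C(C/C=C/[C@@](C)(O)COC(=O)C(C)C)[C@H]1CC=C(COC(=O)C(C)C)[C@@H](O)C1 | target

**Step count.** Total: 8 steps. Longest linear sequence: 6 steps (steps 1, 3, 4, 6, 7, 8).

**Steps most likely to fail**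

Step 3. The discrimination between the two enantiotopic acyl–CH2 bonds may be insufficient, the regiocontrol of the oxidative cyclisation may erode, or the alkyne may oligomerise at nickel. Fallback (known chemistry, resolution instead of asymmetric catalysis): setting out from 2 and 5, the annulation is run under the established achiral conditions (Ni(cod)2, PCy3, toluene, 100 °C) to give racemic 3-[benzyl(dimethyl)silyl]-2-({[tert-butyl(dimethyl)silyl]oxy}methyl)-5-[(triisopropylsilyl)ethynyl]cyclohex-2-en-1-one F1. Preparative chromatography on a chiral stationary phase (supercritical CO2/alcohol) should separate it into 6 and the (5S)-enantiomer of 6 F2, which is set aside. The route is rejoined at 6.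

Step 4. Cleavage of the vinylic C–Si bond may stay incomplete, and the basic fluoride may degrade the 2-(hydroxymethyl)enone (retro-aldol loss of formaldehyde, conjugate addition). Fallback (reduction before desilylation, chemoselective acylation at the end): setting out from 6, Luche reduction (NaBH4, CeCl3·7H2O, MeOH, −78 °C) should give (1S,5R)-3-[benzyl(dimethyl)silyl]-2-({[tert-butyl(dimethyl)silyl]oxy}methyl)-5-[(triisopropylsilyl)ethynyl]cyclohex-2-en-1-ol F3; the cis selectivity may be lower here because the slim alkynyl group biases the ring conformation less. TBAF in THF (rt to 50 °C) on this base-stable allylic alcohol should give (1S,5S)-5-ethynyl-2-(hydroxymethyl)cyclohex-2-en-1-ol F4. Coupling with 9 under the conditions of step 6 should give (1S,5S)-5-[(4E,6R)-6,7-dihydroxy-6-methylhepta-1,4-dien-2-yl]-2-(hydroxymethyl)cyclohex-2-en-1-ol F5. Primary-selective double acylation (i-PrCOCl, 2,4,6-collidine, CH2Cl2, −78 °C) then leads directly to 12, where the route is rejoined.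

Step 6. The branched-to-linear regioselectivity of the ruthenacycle formation may erode, the diol may sequester the cationic catalyst, or the skipped diene may isomerise. Fallback (stepwise allylation and cross-metathesis instead of the Alder-ene union): setting out from 7, Markovnikov hydrostannation (Bu3SnH, Mo(CO)3(CNtBu)3 cat., hydroquinone, THF, 55 °C) should give (5S)-2-(hydroxymethyl)-5-[1-(tributylstannyl)ethenyl]cyclohex-2-en-1-one F6. Stille coupling with allyl bromide (Pd2(dba)3, P(2-furyl)3, DMF) should give (5S)-2-(hydroxymethyl)-5-(penta-1,4-dien-2-yl)cyclohex-2-en-1-one F7. Separately, 8 is homologated with dimethylsulfonium methylide (Me3SI, n-BuLi, THF, −10 °C → rt) to (2R)-2-methylbut-3-ene-1,2-diol F8. Cross-metathesis of F7 with excess F8 (second-generation Grubbs catalyst, CH2Cl2, 40 °C) should give the E-alkene 10, where the route is rejoined.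

**Further compounds**
F1 | step 3 | racemic 3-[benzyl(dimethyl)silyl]-2-({[tert-butyl(dimethyl)silyl]oxy}methyl)-5-[(triisopropylsilyl)ethynyl]cyclohex-2-en-1-one | CC(C)[Si](C(C)C)(C(C)C)C#CC1CC([Si](C)(C)Cc2ccccc2)=C(CO[Si](C)(C)C(C)(C)C)C(=O)C1
F2 | step 3 | (5S)-3-[benzyl(dimethyl)silyl]-2-({[tert-butyl(dimethyl)silyl]oxy}methyl)-5-[(triisopropylsilyl)ethynyl]cyclohex-2-en-1-one | CC(C)[Si](C(C)C)(C(C)C)C#C[C@@H]1CC([Si](C)(C)Cc2ccccc2)=C(CO[Si](C)(C)C(C)(C)C)C(=O)C1
F3 | step 4 | (1S,5R)-3-[benzyl(dimethyl)silyl]-2-({[tert-butyl(dimethyl)silyl]oxy}methyl)-5-[(triisopropylsilyl)ethynyl]cyclohex-2-en-1-ol | CC(C)[Si](C(C)C)(C(C)C)C#C[C@H]1CC([Si](C)(C)Cc2ccccc2)=C(CO[Si](C)(C)C(C)(C)C)[C@@H](O)C1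
F4 | step 4 | (1S,5S)-5-ethynyl-2-(hydroxymethyl)cyclohex-2-en-1-ol | C#C[C@H]1CC=C(CO)[C@@H](O)C1
F5 | step 4 | (1S,5S)-5-[(4E,6R)-6,7-dihydroxy-6-methylhepta-1,4-dien-2-yl]-2-(hydroxymethyl)cyclohex-2-en-1-ol | C=C(C/C=C/[C@@](C)(O)CO)[C@H]1CC=C(CO)[C@@H](O)C1
F6 | step 6 | (5S)-2-(hydroxymethyl)-5-[1-(tributylstannyl)ethenyl]cyclohex-2-en-1-one | C=C([Sn](CCCC)(CCCC)CCCC)[C@H]1CC=C(CO)C(=O)C1
F7 | step 6 | (5S)-2-(hydroxymethyl)-5-(penta-1,4-dien-2-yl)cyclohex-2-en-1-one | C=CCC(=C)[C@H]1CC=C(CO)C(=O)C1
F8 | step 6 | (2R)-2-methylbut-3-ene-1,2-diol | C=C[C@@](C)(O)CO
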